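An equilibrium constant of 5.0 gives the final ratio of L to X, not which species leads at a given time of reading.

| setting | oak | birch |
|---|---|---|
| D | 20 mM | 20 mM |
| time | 100 s | 50 s |

1. which of these there is most of at the end, counted by the D in it, oak (X / Z / L / Q)
2. which of these there is most of at the end, counted by the D in it, birch (X / Z / L / Q)
3. how much there is at the end of the one of these that leads, in percent of the D charged: oak
4. how much there is at the end of the one of these that leads, in percent of the D charged: birch

    D → Z (k1 = 0.0090 s⁻¹)
    G → Q (k2 = 0.94 s⁻¹)
    Q → X (k3 = 0.031 s⁻¹)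
    X ⇌ Z (K4 = 0.36, k4 = 0.053 s⁻¹)
    X ⇌ L (K5 = 5.0, k5 = 0.026 s⁻¹)
    D → G (k6 = 0.10 s⁻¹)

D lasts 9.17 s on average and sends s = 91.7 % of itself into G, the rest going to Z. G passes on to Q with a half-life of 0.74 s, shorter than that lag. This reckoning by hand therefore lands the charge at once, as Q and Z, at the end of the lag, and θ counts the time from there.

Two times remain. The feed time F = 32.3 s is the average stay of Q before it passes into X. The fill time T = 41.1 s is the reciprocal of the forward constant of X into L, scaled by the part of the X and Z pair that is X, plus the backward constant of L. The pair counts as one pool because X and Z settle within 4.99 s, faster than either time.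

With E = 78.6 %, the equilibrium share of L, integrating the rate of L gives, as shares of the D charged:

c_L = E·[1 − e^(−θ/T) + s·F/(T−F)·(e^(−θ/F) − e^(−θ/T))]

Beside it, c_Q = s·e^(−θ/F), and c_X is what Q and L leave, divided by 1 + 0.36. T/F is 1.27, so the two stages run in series at a like pace.

| reckoned | c_Q | c_L | c_X |
|---|---|---|---|
| birch, 50 s | 25.9 % | 26.3 % | 35.2 % |
| oak, 100 s | 5.49 % | 56.9 % | 27.7 % |

The forecast named L for oak at 56 % (52 % to 60 %) and X for birch at 34 % (30 % to 37 %), with the words “by 100 s L has clearly taken over”. The reckoning names the same leaders with higher figures .

Oak ends with L leading at 56.1 %, birch with X at 34.2 %, ahead of Q at 27.5 % and L at 25.9 %. X and L draw level at 60.9 s, which is 1.26 fill times of 41.1 s after the lag. Taking away the passing of X into L, both ways, leaves oak with X at 69.4 % in place of 27.6 % and takes the lead from L, so that step is the main reason for the outcome in oak. The same formula carried to a reading of oak at 4.0 min gives c_L = 77.6 %, and that neighbour holds L at 77.4 %.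

The constants used here are assumed.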